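At late times complex with one exchanged stood level in both earlier runs: it read 15.5% at 2.00 min and 15.6% at 4.00 min in larch, and 35.9% at 2.00 min and 35.9% at 4.00 min in ash. Here a starting complex exchanges ligands with an incoming ligand in a closed, stirred, isothermal flask.

all flasks: starting complex 0.050 M
- larch: incoming ligand 0.013 M; run made earlier
- ash: incoming ligand 0.090 M; run made earlier
- dawn: incoming ligand 0.0250 M; time 5.0 min
- summer: incoming ligand 0.0400 M; time 5.0 min
- autumn: incoming ligand 0.125 M; time 5.0 min

| run | time / min | complex with one exchanged / % | complex with two exchanged / % |
|---|---|---|---|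
| larch | 0.250 | 4.2 | 0 |
| larch | 0.500 | 8.1 | 1.5 |
| larch | 1.00 | 11.4 | 0 |
| larch | 2.00 | 15.5 | 1.1 |
| larch | 4.00 | 15.6 | 0 |
| ash | 0.667 | 29.8 | 2.5 |
| ash | 1.33 | 31.8 | 3.5 |
| ash | 2.00 | 35.9 | 2.8 |
| ash | 3.00 | 35.8 | 0.8 |
| ash | 4.00 | 35.9 | 0 |

(standard deviation of a reading: 1 percentage point)

- final complex with one exchanged, as a percentage of the starting complex charged, for each flask in turn (dawn, summer, autumn)

My first question was whether the asked time lay beyond the rise. Judged by the two earlier runs it did: 5.0 min is 2.50 times the 2.00 min at which both runs already read level, so I treated the three answers as plateau heights.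

The second question was how the plateau follows the charge. Going from larch to ash, the ligand charge rose 6.92-fold, but the plateau rose 2.30-fold. I therefore used the capture share, the part of the charged incoming ligand that stands as complex with one exchanged on the plateau. It read 60.0% in larch and 19.9% in ash.

The third question was how fast that share falls. Taken as a power of the charge, the two readings give an exponent of 0.569. My own reckoning then gave 20.7% for dawn, 25.3% for summer and 41.4% for autumn.

The forecast differed, with 21.8%, 26.5% and 39.2%, on its own ground: “I read these plateaus as equilibria”. Both reckonings rest on the same two plateau readings. Dawn and summer lie between those charges, and autumn lies 1.39-fold beyond ash, where the two sets stood 2.2 percentage points apart.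

The flasks gave 23.2%, 28.6% and 39.4%.

    complex with two exchanged → over-reaction product B (k = 0.0100 s⁻¹)
    2 incoming ligand → self-condensation product (k = 0.670 L mol⁻¹ s⁻¹)
    starting complex + incoming ligand → leaving ligand + complex with one exchanged (k = 0.360 L mol⁻¹ s⁻¹)
    complex with one exchanged + incoming ligand → leaving ligand + complex with two exchanged (k = 0.210 L mol⁻¹ s⁻¹)
    complex with two exchanged → over-reaction product A (k = 1.10 × 10⁻⁴ s⁻¹)
    complex with two exchanged + incoming ligand → leaving ligand + complex with three exchanged (k = 0.330 L mol⁻¹ s⁻¹)

In dawn at 5.00 min, the incoming ligand, the limiting reagent, was down to 0.254% of its charge, with 74.6% of the starting complex still standing and 0.00555 M of self-condensation product formed. Dawn's capture share came to 46.4%. Autumn's came to 15.8%, lower than the 60.0% read in larch by a factor of 3.81.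

The data are simulated for substances that don't exist, and the scatter is random.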